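**Retrosynthetic overview**

- The chalcone C=C is made last by Claisen–Schmidt condensation of an aryl methyl ketone with 4-hydroxybenzaldehyde; the acetyl group is put on the one free position of the trioxygenated ring by bromination, Br–Li exchange and acylation.
- The oxane ring, the only ring formed in the route, is closed in one operation: an acid-catalysed cationic formal [4+2] annulation of a (3S)-1-aryl-1,3-diol (C4–C5–C6–O1 unit) with 4-benzyloxystyrene (C2–C3 unit) makes C3–C4 and O1–C2 together.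
- Enabling feature: oxane C4 is benzylic to the 2,4,6-trioxygenated benzene ring and 1,3 to the oxygen carried by C6, and oxane C2 is benzylic to a para-oxygenated benzene ring. A cation at C4 can therefore take up the styrene CH2, and the new C2 cation sits six atoms from the C6 hydroxyl.
- The diol comes from a 1,3-diketone (Claisen condensation of two commercial pieces); C6 is set by Noyori asymmetric hydrogenation, and C4 and C2 are set in the annulation.

Key step: step 7

Remarks on the chemistry: oxane numbering is O1, C2 (4-oxyphenyl), C4 (trioxygenated aryl), C6 (arylethyl); the target is the all-cis (2S,4R,6S) isomer. Diol 8 is carried as a mixture of C1 epimers because that centre is ionised in step 7. Benzyl ethers flank the cationic centre because an oxonium ion formed from them can only revert, which closes the chroman pathway open to free phenols. Compounds 1, 3, 9 and 18 are taken as commercial.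

Step 1
Reactants: 1 1-(2,6-dihydroxy-4-methoxyphenyl)ethan-1-one
Product: 2 1-[2,6-bis(benzyloxy)-4-methoxyphenyl]ethan-1-one
Conditions: BnBr (2.5 equiv), K2CO3, KI (cat.), DMF, 70 °C
Reagents that add atoms: benzyl bromide, BrCc1ccccc1
Why: Williamson ether synthesis, run hot in DMF because both phenols are hydrogen-bonded to the acetyl group; O-alkylation should dominate with K2CO3 in a dipolar aprotic solvent.

Step 2
Reactants: 3 methyl 3-(4-hydroxyphenyl)propanoate
Product: 4 methyl 3-[4-(benzyloxy)phenyl]propanoate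
Conditions: BnBr, K2CO3, acetone, reflux
Reagents that add atoms: benzyl bromide, BrCc1ccccc1
Why: Williamson ether synthesis of an unhindered phenol; the methyl ester is inert to K2CO3 in acetone.

Step 3
Reactants: 2 1-[2,6-bis(benzyloxy)-4-methoxyphenyl]ethan-1-one; 4 methyl 3-[4-(benzyloxy)phenyl]propanoate
Product: 6 1-[2,6-bis(benzyloxy)-4-methoxyphenyl]-5-[4-(benzyloxy)phenyl]pentane-1,3-dione, via sodium enolate 5 (not isolated)
Conditions: NaH (3 equiv), THF, reflux; 4 (1.3 equiv); aq. HCl work-up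
Reagents that add atoms: none
Why: Crossed Claisen condensation in which the methyl ketone enolate acylates on carbon with the unhindered ester, driven to completion by deprotonation of the 1,3-diketone formed.

Step 4
Reactants: 6 1-[2,6-bis(benzyloxy)-4-methoxyphenyl]-5-[4-(benzyloxy)phenyl]pentane-1,3-dione
Product: 7 (3S)-1-[2,6-bis(benzyloxy)-4-methoxyphenyl]-5-[4-(benzyloxy)phenyl]-3-hydroxypentan-1-one
Conditions: H2 (50 bar), RuCl2[(S)-BINAP](dmf)n (1 mol %), MeOH/CH2Cl2, 50 °C
Reagents that add atoms: none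
Why: Noyori asymmetric hydrogenation of a 1-aryl-1,3-diketone, in which the alkyl-side carbonyl is reduced through the ruthenium chelate with the hindered aryl ketone and (S)-BINAP should give the (3S) carbinol by analogy with β-keto esters; aryl benzyl ethers are inert to this homogeneous catalyst.

Step 5
Reactants: 7 (3S)-1-[2,6-bis(benzyloxy)-4-methoxyphenyl]-5-[4-(benzyloxy)phenyl]-3-hydroxypentan-1-one
Product: 8 (3S)-1-[2,6-bis(benzyloxy)-4-methoxyphenyl]-5-[4-(benzyloxy)phenyl]pentane-1,3-diol (mixture of C1 epimers)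
Conditions: NaBH4 (excess), MeOH/THF, 0 °C to rt; purification on Et3N-deactivated silica
Reagents that add atoms: none
Why: Borohydride reduction of the aryl ketone; the new C1 carbinol centre is formed without control, which does not matter because it is ionised in step 7, and C3 is untouched.

Step 6
Reactants: 9 4-(benzyloxy)benzaldehyde
Product: 10 1-(benzyloxy)-4-ethenylbenzene
Conditions: Ph3PCH3Br, KOtBu, THF, 0 °C to rt
Reagents that add atoms: methyltriphenylphosphonium bromide, C[P+](c1ccccc1)(c1ccccc1)c1ccccc1.[Br-]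
Why: Wittig methylenation of a non-enolisable aromatic aldehyde with the unstabilised ylide.

Step 7
Reactants: 8 (3S)-1-[2,6-bis(benzyloxy)-4-methoxyphenyl]-5-[4-(benzyloxy)phenyl]pentane-1,3-diol; 10 1-(benzyloxy)-4-ethenylbenzene
Product: 13 (2S,4R,6S)-4-[2,6-bis(benzyloxy)-4-methoxyphenyl]-2-[4-(benzyloxy)phenyl]-6-{2-[4-(benzyloxy)phenyl]ethyl}oxane, via benzylic cation 11 (not isolated), via open-chain cation 12 (not isolated)
Conditions: 10 (3 equiv), (PhO)2P(O)OH (10 mol %), 4 Å molecular sieves, CH2Cl2, 0 °C to rt; 8 added over 2 h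
Reagents that add atoms: none
Why: Proposed new method: the acid should ionise only the C1 hydroxyl of 8, which is benzylic to the 2,6-bis(benzyloxy)-4-methoxyphenyl ring, to give cation 11; the CH2 terminus of styrene 10 adds to it (new C3–C4 bond) to give the para-benzyloxybenzylic cation 12, which the C6 hydroxyl captures (new O1–C2 bond), so the whole is a stepwise polar [4+2] annulation of a 1,4-carbon/oxygen dipole with an alkene. The closest known reaction types are the acid-catalysed [4+2] annulation of ortho-hydroxybenzyl alcohols with styrenes to chromans and the Prins cyclisation; new here is that an aliphatic γ-hydroxyl, not a phenol or an oxocarbenium ion, is the second partner. The oxane ring is closed by a 6-exo-trig-type attack of the hydroxyl on the trigonal C2 of 12, whose π-system to the aryl ring stays outside the new ring. Because 11 is far more stabilised than 12, C–C bond formation should pass through a late, product-like chair in which the C6 hydroxyl is already engaged with the developing C2 cation, so that the preset C6 side chain, the bulky C4 aryl and the C2 aryl all sit equatorial: C4 (R) is set by this chair relative to C6 (S), and C2 (S) by equatorial closure, with reversible C2–O ionisation under the acid able to correct a C2 epimer. The step needs 1:1 coupling in preference to styrene oligomerisation and Friedel–Crafts self-alkylation: the intramolecular hydroxyl trap of 12 should outrun a second styrene addition, the product ether ionises less readily than 8, both ortho positions of the cation-bearing ring are blocked (no indane path, and the benzyl ethers cannot dealkylate to a chroman), and excess 10 with slow addition of 8 keeps the electron-rich ring of 8 from competing.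

Step 8
Reactants: 13 (2S,4R,6S)-4-[2,6-bis(benzyloxy)-4-methoxyphenyl]-2-[4-(benzyloxy)phenyl]-6-{2-[4-(benzyloxy)phenyl]ethyl}oxane
Product: 14 (2S,4R,6S)-4-[2,6-bis(benzyloxy)-3-bromo-4-methoxyphenyl]-2-[4-(benzyloxy)phenyl]-6-{2-[4-(benzyloxy)phenyl]ethyl}oxane
Conditions: NBS (1.05 equiv), MeCN/CH2Cl2, −20 to 0 °C, dark
Reagents that add atoms: N-bromosuccinimide, O=C1CCC(=O)N1Br
Why: Electrophilic aromatic bromination of by far the most electron-rich ring, whose two free positions are equivalent by rotation about the C4–aryl bond, so a single monobromide should form.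

Step 9
Reactants: 14 (2S,4R,6S)-4-[2,6-bis(benzyloxy)-3-bromo-4-methoxyphenyl]-2-[4-(benzyloxy)phenyl]-6-{2-[4-(benzyloxy)phenyl]ethyl}oxane
Product: 16 1-[2,4-bis(benzyloxy)-3-{(2S,4R,6S)-2-[4-(benzyloxy)phenyl]-6-{2-[4-(benzyloxy)phenyl]ethyl}oxan-4-yl}-6-methoxyphenyl]ethan-1-one, via aryllithium 15 (not isolated)
Conditions: n-BuLi (1.1 equiv), THF, −78 °C, 10 min; then MeC(O)N(OMe)Me (2 equiv), −78 to −20 °C; aq. NH4Cl
Reagents that add atoms: N-methoxy-N-methylacetamide, CC(=O)N(C)OC
Why: Bromine–lithium exchange, which at −78 °C is faster than any benzylic deprotonation, followed by Weinreb ketone synthesis, whose chelated tetrahedral intermediate stops at the ketone.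

Step 10
Reactants: 16 1-[2,4-bis(benzyloxy)-3-{(2S,4R,6S)-2-[4-(benzyloxy)phenyl]-6-{2-[4-(benzyloxy)phenyl]ethyl}oxan-4-yl}-6-methoxyphenyl]ethan-1-one
Product: 17 1-[2,4-dihydroxy-3-{(2S,4R,6S)-2-(4-hydroxyphenyl)-6-[2-(4-hydroxyphenyl)ethyl]oxan-4-yl}-6-methoxyphenyl]ethan-1-one
Conditions: H2 (1 atm), 10% Pd/C, EtOAc/EtOH, rt, stopped at full debenzylation; acid-free work-up
Reagents that add atoms: none
Why: Hydrogenolysis of the four aryl benzyl ethers, which cleave much faster than the ring C2–O bond of a 2-aryloxane in a neutral medium, while the hindered, hydrogen-bonded aryl ketone should not be reduced.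

Step 11
Reactants: 17 1-[2,4-dihydroxy-3-{(2S,4R,6S)-2-(4-hydroxyphenyl)-6-[2-(4-hydroxyphenyl)ethyl]oxan-4-yl}-6-methoxyphenyl]ethan-1-one; 18 4-hydroxybenzaldehyde
Product: 20 (2E)-1-[2,4-dihydroxy-3-{(2S,4R,6S)-2-(4-hydroxyphenyl)-6-[2-(4-hydroxyphenyl)ethyl]oxan-4-yl}-6-methoxyphenyl]-3-(4-hydroxyphenyl)prop-2-en-1-one, via aldol adduct 19 (not isolated)
Conditions: 18 (3 equiv), KOH (50% aq.), EtOH, rt, argon; then AcOH to pH 6 at 0 °C
Reagents that add atoms: none
Why: Claisen–Schmidt condensation (aldol addition, then E1cB dehydration) should give the thermodynamically favoured E-enone, with concentrated hydroxide compensating for the phenoxide-deactivated partners; no stereocentre is touched and the near-neutral work-up avoids acid-induced isomerisation of the oxane.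

**Compound list**

1 | 1-(2,6-dihydroxy-4-methoxyphenyl)ethan-1-one | CC(=O)c1c(O)cc(OC)cc1O | starting material
2 | 1-[2,6-bis(benzyloxy)-4-methoxyphenyl]ethan-1-one | CC(=O)c1c(OCc2ccccc2)cc(OC)cc1OCc1ccccc1 | intermediate
3 | methyl 3-(4-hydroxyphenyl)propanoate | COC(=O)CCc1ccc(O)cc1 | starting material
4 | methyl 3-[4-(benzyloxy)phenyl]propanoate | COC(=O)CCc1ccc(OCc2ccccc2)cc1 | intermediate
5 | sodium 1-[2,6-bis(benzyloxy)-4-methoxyphenyl]ethen-1-olate (enolate of 2) | [Na+].[O-]C(=C)c1c(OCc2ccccc2)cc(OC)cc1OCc1ccccc1 | intermediate (not isolated)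
6 | 1-[2,6-bis(benzyloxy)-4-methoxyphenyl]-5-[4-(benzyloxy)phenyl]pentane-1,3-dione | O=C(CC(=O)CCc1ccc(OCc2ccccc2)cc1)c1c(OCc2ccccc2)cc(OC)cc1OCc1ccccc1 | intermediate
7 | (3S)-1-[2,6-bis(benzyloxy)-4-methoxyphenyl]-5-[4-(benzyloxy)phenyl]-3-hydroxypentan-1-one | O=C(C[C@H](CCc1ccc(OCc2ccccc2)cc1)O)c1c(OCc2ccccc2)cc(OC)cc1OCc1ccccc1 | intermediate
8 | (3S)-1-[2,6-bis(benzyloxy)-4-methoxyphenyl]-5-[4-(benzyloxy)phenyl]pentane-1,3-diol, C1 epimers | OC(C[C@H](CCc1ccc(OCc2ccccc2)cc1)O)c1c(OCc2ccccc2)cc(OC)cc1OCc1ccccc1 | intermediate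
9 | 4-(benzyloxy)benzaldehyde | O=Cc1ccc(OCc2ccccc2)cc1 | starting material
10 | 1-(benzyloxy)-4-ethenylbenzene | C=Cc1ccc(OCc2ccccc2)cc1 | intermediate
11 | benzylic cation from 8 by loss of the C1 hydroxyl, C3 carbinol centre unchanged | [CH+](C[C@H](CCc1ccc(OCc2ccccc2)cc1)O)c1c(OCc2ccccc2)cc(OC)cc1OCc1ccccc1 | intermediate (not isolated)
12 | open-chain para-benzyloxybenzylic cation after C3–C4 bond formation, C4 and C6 configured as in 13 | COc1cc(OCc2ccccc2)c([C@@H](C[CH+]c2ccc(OCc3ccccc3)cc2)C[C@H](CCc2ccc(OCc3ccccc3)cc2)O)c(OCc2ccccc2)c1 | intermediate (not isolated)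
13 | (2S,4R,6S)-4-[2,6-bis(benzyloxy)-4-methoxyphenyl]-2-[4-(benzyloxy)phenyl]-6-{2-[4-(benzyloxy)phenyl]ethyl}oxane | COc1cc(OCc2ccccc2)c([C@@H]2C[C@H](CCc3ccc(OCc4ccccc4)cc3)O[C@H](c3ccc(OCc4ccccc4)cc3)C2)c(OCc2ccccc2)c1 | intermediate
14 | (2S,4R,6S)-4-[2,6-bis(benzyloxy)-3-bromo-4-methoxyphenyl]-2-[4-(benzyloxy)phenyl]-6-{2-[4-(benzyloxy)phenyl]ethyl}oxane | COc1cc(OCc2ccccc2)c([C@@H]2C[C@H](CCc3ccc(OCc4ccccc4)cc3)O[C@H](c3ccc(OCc4ccccc4)cc3)C2)c(OCc2ccccc2)c1Br | intermediate
15 | aryllithium from 14, lithium in place of bromine | COc1cc(OCc2ccccc2)c([C@@H]2C[C@H](CCc3ccc(OCc4ccccc4)cc3)O[C@H](c3ccc(OCc4ccccc4)cc3)C2)c(OCc2ccccc2)c1[Li] | intermediate (not isolated)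
16 | 1-[2,4-bis(benzyloxy)-3-{(2S,4R,6S)-2-[4-(benzyloxy)phenyl]-6-{2-[4-(benzyloxy)phenyl]ethyl}oxan-4-yl}-6-methoxyphenyl]ethan-1-one | COc1cc(OCc2ccccc2)c([C@@H]2C[C@H](CCc3ccc(OCc4ccccc4)cc3)O[C@H](c3ccc(OCc4ccccc4)cc3)C2)c(OCc2ccccc2)c1C(C)=O | intermediate
17 | 1-[2,4-dihydroxy-3-{(2S,4R,6S)-2-(4-hydroxyphenyl)-6-[2-(4-hydroxyphenyl)ethyl]oxan-4-yl}-6-methoxyphenyl]ethan-1-one | COc1cc(O)c([C@@H]2C[C@H](CCc3ccc(O)cc3)O[C@H](c3ccc(O)cc3)C2)c(O)c1C(C)=O | intermediate
18 | 4-hydroxybenzaldehyde | O=Cc1ccc(O)cc1 | starting material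
19 | aldol adduct: 3-hydroxy-3-(4-hydroxyphenyl)propan-1-one of 17, carbinol epimers | COc1cc(O)c([C@@H]2C[C@H](CCc3ccc(O)cc3)O[C@H](c3ccc(O)cc3)C2)c(O)c1C(=O)CC(O)c1ccc(O)cc1 | intermediate (not isolated)
20 | (2E)-1-[2,4-dihydroxy-3-{(2S,4R,6S)-2-(4-hydroxyphenyl)-6-[2-(4-hydroxyphenyl)ethyl]oxan-4-yl}-6-methoxyphenyl]-3-(4-hydroxyphenyl)prop-2-en-1-one | COc1cc(O)c([C@@H]2C[C@H](CCc3ccc(O)cc3)O[C@H](c3ccc(O)cc3)C2)c(O)c1C(=O)/C=C/c1ccc(O)cc1 | target

**Step count and risks**

Total step count: 11. Longest linear sequence: 9 steps (steps 1, 3, 4, 5, 7, 8, 9, 10, 11).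

Steps most likely to fail:

1. Step 7. Cationic oligomerisation of styrene 10 or Friedel–Crafts self-alkylation of the electron-rich ring may outrun the annulation, and attack on the planar cation without hydroxyl participation may erode facial selectivity at C4. The fallback sets out from 8 and returns at 13, replacing the styrene by a stronger, non-polymerising π-nucleophile and building the ring in two known operations. Commercial 4'-(benzyloxy)acetophenone is converted with TMSOTf/Et3N into trimethyl({1-[4-(benzyloxy)phenyl]ethenyl}oxy)silane F1. Diol 8 is then ionised with catalytic Bi(OTf)3 in CH2Cl2 at −40 °C in the presence of F1; this Mukaiyama-type SN1 alkylation of a trialkoxybenzylic alcohol should give (3R,5S)-3-[2,6-bis(benzyloxy)-4-methoxyphenyl]-1,7-bis[4-(benzyloxy)phenyl]-5-hydroxyheptan-1-one F2 together with its C3 epimer, which would be separated at this stage. Reductive etherification of F2 (Et3SiH, BF3·OEt2, CH2Cl2, −78 °C) should close the oxane through the cyclic oxocarbenium ion, with axial hydride delivery giving the 2,6-cis product 13.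

2. Step 11. Polyphenoxide formation may lower the acidity of the acetyl group and the electrophilicity of the aldehyde so far that condensation stalls while the electron-rich phenoxides slowly oxidise. The fallback sets out from 17 and returns at 20, masking the phenols with groups removable without acid or hydrogen. K2CO3 and allyl bromide in acetone at rt should alkylate the three non-chelated phenols to give 1-[2-hydroxy-6-methoxy-4-(prop-2-en-1-yloxy)-3-{(2S,4R,6S)-2-[4-(prop-2-en-1-yloxy)phenyl]-6-{2-[4-(prop-2-en-1-yloxy)phenyl]ethyl}oxan-4-yl}phenyl]ethan-1-one F3. Claisen–Schmidt condensation of F3 with commercial 4-(allyloxy)benzaldehyde (KOH, EtOH, rt), the standard case of a 2'-hydroxyacetophenone, should give the tetra-O-allyl chalcone (2E)-1-[2-hydroxy-6-methoxy-4-(prop-2-en-1-yloxy)-3-{(2S,4R,6S)-2-[4-(prop-2-en-1-yloxy)phenyl]-6-{2-[4-(prop-2-en-1-yloxy)phenyl]ethyl}oxan-4-yl}phenyl]-3-[4-(prop-2-en-1-yloxy)phenyl]prop-2-en-1-one F4. Allyl transfer to morpholine with Pd(PPh3)4 in THF at rt (Tsuji–Trost-type deallylation) should then give 20.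

3. Step 9. Proton transfer from the enolisable amide to the hindered aryllithium (net protodebromination), or metalation of a neighbouring OCH2Ph group on warming, may compete with acylation. The fallback sets out from 14 and returns at 16, using a non-enolisable electrophile and adjusting the oxidation level afterwards. Br–Li exchange (n-BuLi, THF, −78 °C) and quenching with DMF should give 2,4-bis(benzyloxy)-3-{(2S,4R,6S)-2-[4-(benzyloxy)phenyl]-6-{2-[4-(benzyloxy)phenyl]ethyl}oxan-4-yl}-6-methoxybenzaldehyde F5. Addition of MeMgBr (THF, −78 °C) should give 1-[2,4-bis(benzyloxy)-3-{(2S,4R,6S)-2-[4-(benzyloxy)phenyl]-6-{2-[4-(benzyloxy)phenyl]ethyl}oxan-4-yl}-6-methoxyphenyl]ethan-1-ol F6 as carbinol epimers, and Dess–Martin oxidation buffered with NaHCO3 in CH2Cl2 should give 16.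

**Further compounds**

F1 | step 7 | trimethyl({1-[4-(benzyloxy)phenyl]ethenyl}oxy)silane | C=C(O[Si](C)(C)C)c1ccc(OCc2ccccc2)cc1
F2 | step 7 | (3R,5S)-3-[2,6-bis(benzyloxy)-4-methoxyphenyl]-1,7-bis[4-(benzyloxy)phenyl]-5-hydroxyheptan-1-one | O=C(C[C@@H](C[C@H](CCc1ccc(OCc2ccccc2)cc1)O)c1c(OCc2ccccc2)cc(OC)cc1OCc1ccccc1)c1ccc(OCc2ccccc2)cc1
F3 | step 11 | 1-[2-hydroxy-6-methoxy-4-(prop-2-en-1-yloxy)-3-{(2S,4R,6S)-2-[4-(prop-2-en-1-yloxy)phenyl]-6-{2-[4-(prop-2-en-1-yloxy)phenyl]ethyl}oxan-4-yl}phenyl]ethan-1-one | COc1cc(OCC=C)c([C@@H]2C[C@H](CCc3ccc(OCC=C)cc3)O[C@H](c3ccc(OCC=C)cc3)C2)c(O)c1C(C)=O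
F4 | step 11 | (2E)-1-[2-hydroxy-6-methoxy-4-(prop-2-en-1-yloxy)-3-{(2S,4R,6S)-2-[4-(prop-2-en-1-yloxy)phenyl]-6-{2-[4-(prop-2-en-1-yloxy)phenyl]ethyl}oxan-4-yl}phenyl]-3-[4-(prop-2-en-1-yloxy)phenyl]prop-2-en-1-one | COc1cc(OCC=C)c([C@@H]2C[C@H](CCc3ccc(OCC=C)cc3)O[C@H](c3ccc(OCC=C)cc3)C2)c(O)c1C(=O)/C=C/c1ccc(OCC=C)cc1
F5 | step 9 | 2,4-bis(benzyloxy)-3-{(2S,4R,6S)-2-[4-(benzyloxy)phenyl]-6-{2-[4-(benzyloxy)phenyl]ethyl}oxan-4-yl}-6-methoxybenzaldehyde | COc1cc(OCc2ccccc2)c([C@@H]2C[C@H](CCc3ccc(OCc4ccccc4)cc3)O[C@H](c3ccc(OCc4ccccc4)cc3)C2)c(OCc2ccccc2)c1C=O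
F6 | step 9 | 1-[2,4-bis(benzyloxy)-3-{(2S,4R,6S)-2-[4-(benzyloxy)phenyl]-6-{2-[4-(benzyloxy)phenyl]ethyl}oxan-4-yl}-6-methoxyphenyl]ethan-1-ol, carbinol epimers | COc1cc(OCc2ccccc2)c([C@@H]2C[C@H](CCc3ccc(OCc4ccccc4)cc3)O[C@H](c3ccc(OCc4ccccc4)cc3)C2)c(OCc2ccccc2)c1C(C)O
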